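## The problem

Asplenetin (11) is an achiral flavone. Its 4H-chromen-4-one core joins a phloroglucinol-type ring A (hydroxyls at C5 and C7) to a pyranone ring C that carries a 3,4,5-trihydroxyphenyl ring B at C2 and a saturated 3-methylbutyl chain at C3. The difficulty is connectivity, not configuration: ring C must be closed with a fully substituted C2=C3 bond, and a five-carbon chain with no functional handle must be bonded to C3. That position cannot simply be alkylated, because flavanone enolates expel the ring A phenoxide and flavones are not nucleophilic there. No stereocentre survives in 11. C2 and C3 are stereogenic only at the flavanone stage, where C2 would steer C3 towards trans, and both are flattened by the later dehydrogenation, so no stereocontrol has to be paid for. The five phenols, above all the pyrogallol unit of ring B, are oxidised easily by air in base and would not survive radical or organometallic steps; they must travel as robust ethers and be released last, under acid. A short route is possible because of the C4(=O)–C3–CH2–CH2 array. If the chain is cut between its first and second carbon, C3 and the first chain carbon become the two ends of a vinyl group, C4 becomes a formyl carbon on ring A, and the O1–C2 ether bond ties the two together. A four-carbon radical adding to the vinyl terminus then gives a C3 radical placed for six-membered closure onto the formyl carbon, so chain and ring C are completed in one event.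

## Retrosynthesis

**11 ⇒ 10.** The last operation should only unmask. The five O–H bonds of 11 are taken back to O–CH3 bonds in the pentamethyl ether 10. Methyl ethers are preferred to benzyl or acetal groups because they have no weak C–H bond and withstand hot aqueous acid, both of which matter in the radical step. The price is a forcing Lewis-acid cleavage at the end, which the saturated chain and the pyranone of 10 should tolerate. The gain is in handling: 10 is not air-sensitive.

**10 ⇒ 9.** The C2=C3 double bond of 10 is taken back to the flavanone 9. This change of oxidation level lets C3 be sp3 and so be the product of a radical ring closure. The neighbouring option, keeping the flavone and attaching the chain by halogenation and cross-coupling at C3, would have to compete with halogenation of the electron-rich ring A. Forward, a flavanone-to-flavone dehydrogenation is needed; it removes both stereocentres of 9, so any cis/trans mixture of 9 will serve.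

**9 ⇒ 7 + 8 (key cut).** Two bonds of 9 are cut at once: C3–C4, and the bond between the first and second carbon of the side chain. This leaves the aldehyde-tethered allyl ether 7, whose formyl carbon is the future C4 and whose vinyl group supplies C3 and the first chain carbon. The other piece is 3-methylbutanoic acid (8), whose alkyl part is the remaining four carbons and whose carboxyl group is lost. The neighbouring cuts are weaker. Cutting only the C3–chain bond asks for alkylation of a flavanone enolate, which ring-opens. Cutting only O1–C2 leads to an open-chain α-alkyl enone whose aldol assembly from a hindered long-chain aryl ketone is slow and needs a separate ketone synthesis. The simplification is large: a bicyclic ketone with two stereocentres becomes an open diaryl ether with one stereocentre plus a commodity acid. Forward, the reaction must generate a primary alkyl radical under conditions that 7 survives, add it at the terminal alkene carbon only, and close the six-membered ring on the carbonyl carbon. The silver-catalysed oxidative decarboxylation cascade of 2-(allyloxy)benzaldehydes does this; 7 differs from the usual substrates by the aryl group on the allylic carbon.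

**7 ⇒ 4 + 5.** The O1–C2 bond of 7 is cut to give the salicylaldehyde 5, used as its sodium salt 6, and the branched allylic methyl carbonate 4. Direct SN2 alkylation with a secondary 1-arylallyl halide is not viable: such halides are unstable and react at the unhindered terminus to give the linear isomer of 7. An (allyl)iridium intermediate is instead attacked at the substituted terminus. Both precursors are simple: a commercial phenol and a benzaldehyde extended by two carbons. The forward step must keep the branched connectivity and tolerate the free aldehyde; enantiocontrol is not needed.

**4 ⇒ 1 + 2.** Carbonate 4 is cut at the bond between the carbinol carbon and the vinyl group and at its O–acyl bond. This gives 3,4,5-trimethoxybenzaldehyde (1) and vinylmagnesium bromide (2); their adduct, alkoxide 3, is acylated in the same flask. Both are commercial, so the analysis ends here. The linear isomer of 4 would serve the iridium step equally but takes two more steps to make.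

## Roads not taken

**Alternative 1:** Carbon monoxide as C4. The cut falls on both sides of the carbonyl carbon, C4a–C4 and C4–C3, so that C4 comes from carbon monoxide (A4). In the forward key step three components would be joined by a zerovalent palladium catalyst with a wide-bite-angle bisphosphine: the ring A iodide 2-iodo-1,5-dimethoxy-3-(methoxymethoxy)benzene (A2), A4, and the enolate of 5-methyl-1-(3,4,5-trimethoxyphenyl)hexan-1-one (A3). The product is the 2-alkyl-1,3-diketone A1. Acid would then remove the methoxymethyl group and cyclodehydrate, arriving at 10 without any change of oxidation level.
- Merits: the skeleton is complete in one step, there is no stereochemistry, and no oxidant comes near the electron-rich rings.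
- Weak points: they are steric. A2 is flanked by two oxygen substituents, so its acylpalladium species is hindered, and the enolate of A3 is substituted at its α-carbon. O-acylation, direct arylation without uptake of A4, and slow C-acylation all compete. A2 and A3 are not commercial and cost about two steps each, for about seven steps in total, and A4 must be handled under pressure or generated ex situ.
- Comparison: this road is better in tolerance of the methoxyarenes and avoids the dehydrogenation. The chosen plan sets against it five steps from four purchased materials, a chain taken from a bulk acid instead of being built into a ketone, and a key step whose regiochemistry is fixed by the substrate.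

**Alternative 2:** Danheiser benzannulation of ring A. Here ring A is built, not bought. The four bonds C8–C8a, C7–C8, C5–C6 and C4a–C5 are cut, leaving the diazoketone 2-diazo-1-[5-(3-methylbutyl)-4-oxo-6-(3,4,5-trimethoxyphenyl)-4H-pyran-2-yl]ethan-1-one (A6) and ethoxyacetylene (A7). Forward, irradiation of A6 would induce Wolff rearrangement. The pyranonylketene would combine with A7 by [2+2] addition, four-electron ring opening and six-electron ring closure to give the 5-hydroxy-7-ethoxyflavone A5. A single ether cleavage then leads to 11.
- Merits: ring A is regiochemically unambiguous, the flavone oxidation level is present from the outset, the oxygens at C5 and C7 are differentiated, and the endgame is the shortest of the four plans.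
- Weak points: the differentiation buys nothing here, because both oxygens end as free phenols, and ring A is the one part of the molecule that can be bought with the right oxygenation. The cost moves into A6, a multistep target in which the problem of placing the 3-methylbutyl chain next to the carbonyl returns unsolved. Photolysis must also compete with absorption by the pyranone and trimethoxyphenyl chromophores, and A7 is volatile and sensitive.
- Comparison: after its key step this road is one step shorter than the chosen plan and uses no persulfate. The chosen plan answers with a far shorter overall sequence and precursors one or two steps from catalogue compounds.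

**Alternative 3:** Palladium-mediated ynone cyclisation with oxygen-to-carbon prenyl transfer. The cuts are O1–C2 and the bond from C3 to the chain. Both fragments sit in one molecule, the ynone 1-{2,4-dimethoxy-6-[(3-methylbut-2-en-1-yl)oxy]phenyl}-3-(3,4,5-trimethoxyphenyl)prop-2-yn-1-one (A9). A zerovalent palladium catalyst would ionise the aryl prenyl ether, the phenoxide would add 6-endo to the alkyne carbon bearing ring B, and the C3–palladium bond would be allylated by the prenyl unit to give the 3-prenylflavone A8. Hydrogenation of the side-chain alkene would then give 10.
- Merits: ring C forms directly as a flavone, the chain arrives whole after first serving as the protecting group of the ring A phenol, and the conditions are neutral and non-oxidising, which suits the electron-rich rings better than persulfate.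
- Weak points: they are concentrated in the key step. The allyl unit can be delivered at its CH2 or at its dimethyl-substituted terminus, the phenoxide can close 5-exo, protonation in place of allyl transfer would give a flavone without the chain, and crossover between molecules is possible. A9 needs about three steps from 5 plus an arylalkyne, and the extra hydrogenation must leave the C2=C3 bond alone, so the count is six to seven steps.
- Comparison: in mildness this road is at least equal to the chosen plan, and it needs no dehydrogenation. The chosen plan sets against it a shorter sequence, no late hydrogenation, and regiochemistry and ring size that follow from substrate geometry, not from catalyst control.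

Key step: step 3

Remark on the chemistry: 11 is achiral, so all chiral intermediates are made and used as racemates; where a SMILES shows one enantiomer, the racemate is meant.

## Route

Step 1
Reactants: 1 3,4,5-trimethoxybenzaldehyde; 2 vinylmagnesium bromide
Product: 4 methyl 1-(3,4,5-trimethoxyphenyl)prop-2-en-1-yl carbonate (racemic), via bromomagnesium allylic alkoxide 3 (not isolated)
Conditions: THF, −20 → 0 °C; then ClCO2Me, 0 °C → rt
Reagents that add atoms: methyl chloroformate, COC(=O)Cl
Why: Grignard 1,2-addition of 2 to the aldehyde of 1, followed by O-acylation of the magnesium alkoxide 3 with the chloroformate in the same flask, a standard one-pot entry to branched allylic carbonates; the new stereocentre (the future C2) is formed racemic and needs no control because step 4 destroys it.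

Step 2
Reactants: 4 methyl 1-(3,4,5-trimethoxyphenyl)prop-2-en-1-yl carbonate; 5 2-hydroxy-4,6-dimethoxybenzaldehyde
Product: 7 2,4-dimethoxy-6-{[1-(3,4,5-trimethoxyphenyl)prop-2-en-1-yl]oxy}benzaldehyde (racemic), via sodium 2-formyl-3,5-dimethoxyphenolate 6 (not isolated)
Conditions: 5, NaH, THF, 0 °C → rt; then 4, [Ir(cod)Cl]2 (2 mol%), racemic BINOL-derived N,N-bis(1-phenylethyl)phosphoramidite (4 mol%), THF, 50 °C
Reagents that add atoms: none
Why: Iridium-catalysed allylic etherification of an allylic carbonate with a phenoxide: ionisation of 4 gives an (allyl)iridium complex that phenoxide 6 attacks at the aryl-substituted terminus, the regiochemistry typical of iridium, so the branched ether should form and not its linear isomer; the methyl carbonate leaving group collapses to CO2 and methoxide. The stereocentre is racemic by design (racemic ligand), and the aldehyde is carried unprotected as a spectator.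

Step 3
Reactants: 7 2,4-dimethoxy-6-{[1-(3,4,5-trimethoxyphenyl)prop-2-en-1-yl]oxy}benzaldehyde; 8 3-methylbutanoic acid
Product: 9 trans-5,7-dimethoxy-3-(3-methylbutyl)-2-(3,4,5-trimethoxyphenyl)chroman-4-one (racemic, 2R*,3S*)
Conditions: 8 (3 equiv), AgNO3 (20 mol%), K2S2O8 (2.5 equiv, added in portions), MeCN/H2O (1:1), 70 °C, Ar
Reagents that add atoms: none
Why: Persulfate raises the silver catalyst to its divalent state, which oxidises the carboxylate of 8; the acyloxy radical loses CO2, and the nucleophilic isobutyl radical adds to the unsubstituted terminus of the vinyl group of 7, making the bond between the first and second chain carbon. The secondary radical now at C3 attacks the formyl carbon (C3–C4), and the benzylic alkoxy radical passes by a 1,2-hydrogen shift into a ketyl radical that divalent silver or persulfate oxidises to the ketone. The closest known reaction type is the silver-catalysed decarboxylative alkylation/acylation cascade of 2-(allyloxy)benzaldehydes with aliphatic acids to 3-alkylchroman-4-ones; 7 is such an aldehyde with an extra aryl group on the allylic carbon. Ring C closes in the 6-exo-trig mode, a carbon radical adding to the carbon end of the C=O bond. The new stereocentre C3 is set by the existing C2: in a chair-like closure the aryl group and the growing chain both lie pseudo-equatorial, which gives the trans isomer, and C3 can also epimerise to trans because it is α to the ketone; any cis isomer is carried along since step 4 removes both centres. The step needs addition at the terminal alkene carbon (secured by the monosubstituted alkene, which offers an open CH2 end and a secondary radical), closure on carbon in a six-membered ring (secured by the ortho tether), and chemoselectivity over hydrogen abstraction at the doubly activated C2–H and over oxidation of the methoxyarenes. That last demand is met by methyl ethers without weak C–H bonds, by an excess of 8 that intercepts the oxidant and buffers the KHSO4 formed, and by portionwise addition of K2S2O8; any 10 formed by over-oxidation does no harm, since step 4 makes it anyway.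

Step 4
Reactants: 9 trans-5,7-dimethoxy-3-(3-methylbutyl)-2-(3,4,5-trimethoxyphenyl)chroman-4-one
Product: 10 5,7-dimethoxy-3-(3-methylbutyl)-2-(3,4,5-trimethoxyphenyl)-4H-chromen-4-one
Conditions: I2 (20 mol%), DMSO, 130 °C
Reagents that add atoms: none
Why: Iodine-catalysed dehydrogenation of a flavanone in DMSO: acid-promoted enolisation towards C3, iodination and loss of HI across C2–C3, with DMSO re-oxidising HI to I2; formation of the 4-pyranone drives it, an exocyclic alkene isomer or a ring-opened enone would funnel to the same product under these conditions, and both stereocentres of 9 disappear, so its cis/trans composition is immaterial.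

Step 5
Reactants: 10 5,7-dimethoxy-3-(3-methylbutyl)-2-(3,4,5-trimethoxyphenyl)-4H-chromen-4-one
Product: 11 asplenetin [5,7-dihydroxy-3-(3-methylbutyl)-2-(3,4,5-trihydroxyphenyl)-4H-chromen-4-one]
Conditions: BBr3 (excess), CH2Cl2, −78 °C → rt; then MeOH, aq. HCl, Ar
Reagents that add atoms: none
Why: Lewis-acid cleavage of aryl methyl ethers with BBr3 (bromide attacks the methyl group of the boron-complexed ether); the 5-methoxy group should go first through chelation to the C4 carbonyl, and excess reagent with warming should take the other four, while the saturated chain and the pyranone are inert; acidic, oxygen-free work-up protects the pyrogallol ring.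

## Compound list

1 | 3,4,5-trimethoxybenzaldehyde | COc1cc(C=O)cc(OC)c1OC | starting material
2 | vinylmagnesium bromide | C=C[Mg]Br | starting material
3 | bromomagnesium 1-(3,4,5-trimethoxyphenyl)prop-2-en-1-olate (racemic; one enantiomer drawn) | C=C[C@@H](O[Mg]Br)c1cc(OC)c(OC)c(OC)c1 | intermediate
4 | methyl 1-(3,4,5-trimethoxyphenyl)prop-2-en-1-yl carbonate (racemic; one enantiomer drawn) | C=C[C@@H](OC(=O)OC)c1cc(OC)c(OC)c(OC)c1 | intermediate
5 | 2-hydroxy-4,6-dimethoxybenzaldehyde | COc1cc(O)c(C=O)c(OC)c1 | starting material
6 | sodium 2-formyl-3,5-dimethoxyphenolate | [Na+].[O-]c1cc(OC)cc(OC)c1C=O | intermediate
7 | 2,4-dimethoxy-6-{[1-(3,4,5-trimethoxyphenyl)prop-2-en-1-yl]oxy}benzaldehyde (racemic; one enantiomer drawn) | C=C[C@H](c1cc(OC)c(OC)c(OC)c1)Oc1cc(OC)cc(OC)c1C=O | intermediate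
8 | 3-methylbutanoic acid | CC(C)CC(=O)O | starting material
9 | trans-5,7-dimethoxy-3-(3-methylbutyl)-2-(3,4,5-trimethoxyphenyl)chroman-4-one (racemic; 2R,3S enantiomer drawn) | CC(C)CC[C@H]1[C@H](c2cc(OC)c(OC)c(OC)c2)Oc2cc(OC)cc(OC)c2C1=O | intermediate
10 | 5,7-dimethoxy-3-(3-methylbutyl)-2-(3,4,5-trimethoxyphenyl)-4H-chromen-4-one | CC(C)CCc1c(-c2cc(OC)c(OC)c(OC)c2)oc2cc(OC)cc(OC)c2c1=O | intermediate
11 | asplenetin, 5,7-dihydroxy-3-(3-methylbutyl)-2-(3,4,5-trihydroxyphenyl)-4H-chromen-4-one | CC(C)CCc1c(-c2cc(O)c(O)c(O)c2)oc2cc(O)cc(O)c2c1=O | target

## Step count and risk

Total step count: 5. Longest linear sequence: 5 steps (1 → 4 → 7 → 9 → 10 → 11); 5 and 8 enter as purchased materials.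

**Step 3 (key step).** The most likely failure is oxidative degradation of 7 before the cascade starts. Addition of a primary alkyl radical to an unactivated alkene is slow. In that time sulfate radical anion or divalent silver can abstract the benzylic, allylic, α-oxygenated hydrogen at C2, or oxidise the trimethoxyphenyl ring. The hot, increasingly acidic aqueous medium can also ionise the 1-arylallyl aryl ether. Finally, the C3 radical can fragment by loss of the aryloxy group instead of cyclising onto the hindered, doubly ortho-substituted aldehyde.

Fallback, closing ring C by ionic chemistry without any radical: it sets out from 1. BF3·OEt2-promoted acylation of 3,5-dimethoxyphenol with 5-methylhexanoic acid would give 1-(2-hydroxy-4,6-dimethoxyphenyl)-5-methylhexan-1-one F1. Condensation of F1 with 1 under pyrrolidine in ethanol at reflux (Kabbe-type aldol condensation) would pass through (2E)-1-(2-hydroxy-4,6-dimethoxyphenyl)-5-methyl-2-[(3,4,5-trimethoxyphenyl)methylidene]hexan-1-one F2. The phenol of F2 adds to the enone (oxa-Michael) to close ring C, and the route is rejoined at 9.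

**Step 2.** The most likely failure is loss of the branched connectivity. The ortho-formyl aryloxide is a good leaving group, so the product ether can re-ionise on iridium and isomerise to the conjugated linear ether. The chelating, stabilised phenoxide 6 may also attack the (allyl)iridium complex too slowly.

Fallback, SN2 displacement at an oxyphosphonium centre in place of an allyl-metal intermediate: it sets out from 1. Addition of 2 and aqueous quench of alkoxide 3 would give 1-(3,4,5-trimethoxyphenyl)prop-2-en-1-ol F3. Mitsunobu coupling of F3 with 5 (PPh3, DIAD, THF, 0 °C → rt) would rejoin the route at 7. Attack at the vinyl terminus (SN2') is the thing to check there.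

**Step 5.** The most likely failures are incomplete ether cleavage and oxidation during isolation. The 7-methoxy group has no neighbouring carbonyl to assist it and is the slowest to go, so partially methylated material may persist. The pyrogallol ring of the product can be oxidised by air during work-up or chromatography.

Fallback, protic demethylation with purification through a stable derivative: it sets out from 10. A melt of pyridinium chloride at 190 °C under argon would cleave all five ethers. The crude phenol would be acetylated directly (Ac2O, pyridine) to 3-(3-methylbutyl)-4-oxo-2-(3,4,5-triacetoxyphenyl)-4H-chromene-5,7-diyl diacetate F4, which is air-stable and can be chromatographed. Deacetylation with HCl in methanol under argon would arrive at 11.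

## Further compounds

F1 | step 3 | 1-(2-hydroxy-4,6-dimethoxyphenyl)-5-methylhexan-1-one | CC(C)CCCC(=O)c1c(O)cc(OC)cc1OC
F2 | step 3 | (2E)-1-(2-hydroxy-4,6-dimethoxyphenyl)-5-methyl-2-[(3,4,5-trimethoxyphenyl)methylidene]hexan-1-one | CC(C)CC/C(C(=O)c1c(O)cc(OC)cc1OC)=C\c1cc(OC)c(OC)c(OC)c1
F3 | step 2 | 1-(3,4,5-trimethoxyphenyl)prop-2-en-1-ol (racemic; one enantiomer drawn) | C=C[C@@H](O)c1cc(OC)c(OC)c(OC)c1
F4 | step 5 | 3-(3-methylbutyl)-4-oxo-2-(3,4,5-triacetoxyphenyl)-4H-chromene-5,7-diyl diacetate | CC(C)CCc1c(-c2cc(OC(C)=O)c(OC(C)=O)c(OC(C)=O)c2)oc2cc(OC(C)=O)cc(OC(C)=O)c2c1=O
A1 | alternative 1 | 1-[2,4-dimethoxy-6-(methoxymethoxy)phenyl]-2-(3-methylbutyl)-3-(3,4,5-trimethoxyphenyl)propane-1,3-dione (racemic, enolisable centre) | COCOc1cc(OC)cc(OC)c1C(=O)C(CCC(C)C)C(=O)c1cc(OC)c(OC)c(OC)c1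
A2 | alternative 1 | 2-iodo-1,5-dimethoxy-3-(methoxymethoxy)benzene | COCOc1cc(OC)cc(OC)c1I
A3 | alternative 1 | 5-methyl-1-(3,4,5-trimethoxyphenyl)hexan-1-one | CC(C)CCCC(=O)c1cc(OC)c(OC)c(OC)c1
A4 | alternative 1 | carbon monoxide | [C-]#[O+]
A5 | alternative 2 | 7-ethoxy-5-hydroxy-3-(3-methylbutyl)-2-(3,4,5-trimethoxyphenyl)chromen-4-one | CCOc1cc(O)c2c(c1)oc(-c1cc(OC)c(OC)c(OC)c1)c(CCC(C)C)c2=O
A6 | alternative 2 | 2-diazo-1-[5-(3-methylbutyl)-4-oxo-6-(3,4,5-trimethoxyphenyl)-4H-pyran-2-yl]ethan-1-one | [N-]=[N+]=CC(=O)c1cc(=O)c(CCC(C)C)c(-c2cc(OC)c(OC)c(OC)c2)o1
A7 | alternative 2 | ethoxyacetylene | CCOC#C
A8 | alternative 3 | 5,7-dimethoxy-3-(3-methylbut-2-enyl)-2-(3,4,5-trimethoxyphenyl)chromen-4-one | CC(C)=CCc1c(-c2cc(OC)c(OC)c(OC)c2)oc2cc(OC)cc(OC)c2c1=O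
A9 | alternative 3 | 1-{2,4-dimethoxy-6-[(3-methylbut-2-en-1-yl)oxy]phenyl}-3-(3,4,5-trimethoxyphenyl)prop-2-yn-1-one | CC(C)=CCOc1cc(OC)cc(OC)c1C(=O)C#Cc1cc(OC)c(OC)c(OC)c1
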